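## Retrosynthetic overview

- The target is reached from a racemic 3-aryl-3-hydroxy-5,7-bis(methoxymethoxy)chroman-4-one by loss of water across C2–C3 and removal of three MOM ethers.
- The strategy rests on C4 (ring C carbonyl carbon, on ring A) and C3 (the carbon bearing ring B) both being carbonyl-derived carbons joined through O1–C2. Cutting C3–C4 gives a ring A aldehyde tethered by O1–C2H2 to a ring B aryl ketone; carbene umpolung of the aldehyde re-forms C3–C4 and closes ring C.
- The keto-aldehyde is cut at O1–C2 (Williamson) into 2-hydroxy-4,6-bis(methoxymethoxy)benzaldehyde and a ring B phenacyl bromide.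
- The ring B piece comes from acetovanillone: O-(1,1-dimethylpropargyl)ation, semihydrogenation and aromatic Claisen shift place the prenyl group at C5'; MOM protection and bromination through the silyl enol ether follow.
- Rings A and B are bought as arenes; ring C is the only ring formed (step 8).

Key step: step 8

Assumption: the target is achiral; the one stereocentre made on the way (C3 of the chromanone) is carried as a racemate and is removed in step 9. "Prenyl" means 3-methylbut-2-en-1-yl throughout.

## Route

Step 1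
Reactants: 1 4'-hydroxy-3'-methoxyacetophenone (acetovanillone); 2 2-methylbut-3-yn-2-ol
Product: 4 1-[3-methoxy-4-(2-methylbut-3-yn-2-yloxy)phenyl]ethan-1-one, via 2-methylbut-3-yn-2-yl trifluoroacetate 3 (not isolated)
Conditions: 2, (CF3CO)2O, DBU, MeCN, −5 °C; then 1, DBU, CuCl2·2H2O (cat.), MeCN, 0 °C → rt
Reagents that add atoms: none
Why: Copper-catalysed propargylic substitution (Godfrey-type O-alkylation), in which the tertiary propargylic trifluoroacetate ionises as a copper-acetylide-stabilised cation that the acidic para-acyl phenoxide captures, should give the hindered tertiary aryl ether that direct SN2 alkylation cannot.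

Step 2
Reactants: 4 1-[3-methoxy-4-(2-methylbut-3-yn-2-yloxy)phenyl]ethan-1-one
Product: 5 1-[3-methoxy-4-(2-methylbut-3-en-2-yloxy)phenyl]ethan-1-one
Conditions: H2 (1 atm), 5% Pd/CaCO3 poisoned with Pb(OAc)2, quinoline, EtOAc, rt
Reagents that add atoms: none
Why: Lindlar semihydrogenation adds one equivalent of H2 to the terminal alkyne on poisoned palladium and should stop at the alkene without touching the aryl ketone.

Step 3
Reactants: 5 1-[3-methoxy-4-(2-methylbut-3-en-2-yloxy)phenyl]ethan-1-one
Product: 6 1-[4-hydroxy-3-methoxy-5-(3-methylbut-2-en-1-yl)phenyl]ethan-1-one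
Conditions: PhNEt2, 130 °C
Reagents that add atoms: none
Why: Aromatic Claisen rearrangement ([3,3]-sigmatropic shift) of the 1,1-dimethylallyl aryl ether to C5, the only free ortho position, turns the reverse-prenyl ether into the C-prenyl group, and tautomerisation of the dienone restores the phenol; the basic solvent suppresses acid-induced chroman formation.

Step 4
Reactants: 6 1-[4-hydroxy-3-methoxy-5-(3-methylbut-2-en-1-yl)phenyl]ethan-1-one
Product: 7 1-[3-methoxy-4-(methoxymethoxy)-5-(3-methylbut-2-en-1-yl)phenyl]ethan-1-one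
Conditions: MOMCl, iPr2NEt, Bu4NI (cat.), CH2Cl2, 0 °C → reflux
Reagents that add atoms: chloromethyl methyl ether (MOMCl), COCCl
Why: O-Alkylation of the phenol with the reactive α-chloro ether under amine base (MOM ether formation) should protect the flanked hydroxyl without enolising the methyl ketone.

Step 5
Reactants: 7 1-[3-methoxy-4-(methoxymethoxy)-5-(3-methylbut-2-en-1-yl)phenyl]ethan-1-one
Product: 9 2-bromo-1-[3-methoxy-4-(methoxymethoxy)-5-(3-methylbut-2-en-1-yl)phenyl]ethan-1-one, via trimethylsilyl enol ether 8 (not isolated)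
Conditions: LiN(SiMe3)2, Me3SiCl, THF, −78 °C; crude enol ether, then NBS, NaHCO3, THF, −78 °C → 0 °C
Reagents that add atoms: N-bromosuccinimide (NBS), O=C1CCC(=O)N1Br
Why: Kinetic enolisation with O-silylation followed by electrophilic bromination of the silyl enol ether should give the phenacyl bromide regiospecifically, because the enol ether is far more nucleophilic than the prenyl alkene or the arene at −78 °C and the non-acidic conditions spare the MOM ether.

Step 6
Reactants: 10 2,4,6-trihydroxybenzaldehyde
Product: 11 2-hydroxy-4,6-bis(methoxymethoxy)benzaldehyde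
Conditions: MOMCl (2.1 equiv), iPr2NEt, CH2Cl2, 0 °C
Reagents that add atoms: chloromethyl methyl ether (MOMCl), COCCl
Why: Regioselective phenol alkylation should stop at the bis-MOM ether because the last ortho hydroxyl is held in a strong hydrogen bond to the aldehyde and is the least nucleophilic.

Step 7
Reactants: 9 2-bromo-1-[3-methoxy-4-(methoxymethoxy)-5-(3-methylbut-2-en-1-yl)phenyl]ethan-1-one; 11 2-hydroxy-4,6-bis(methoxymethoxy)benzaldehyde
Product: 12 2-{2-[3-methoxy-4-(methoxymethoxy)-5-(3-methylbut-2-en-1-yl)phenyl]-2-oxoethoxy}-4,6-bis(methoxymethoxy)benzaldehyde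
Conditions: K2CO3, acetone, 0 °C → rt
Reagents that add atoms: none
Why: Williamson ether synthesis by SN2 displacement of the very reactive phenacyl bromide with the potassium phenoxide of 11 forms O1–C2 at or below room temperature, mild enough to stop before the product undergoes intramolecular aldol condensation (Rap–Stoermer pathway).

Step 8
Reactants: 12 2-{2-[3-methoxy-4-(methoxymethoxy)-5-(3-methylbut-2-en-1-yl)phenyl]-2-oxoethoxy}-4,6-bis(methoxymethoxy)benzaldehyde
Product: 13 racemic 3-hydroxy-3-[3-methoxy-4-(methoxymethoxy)-5-(3-methylbut-2-en-1-yl)phenyl]-5,7-bis(methoxymethoxy)chroman-4-one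
Conditions: 2-(pentafluorophenyl)-6,7-dihydro-5H-pyrrolo[2,1-c][1,2,4]triazol-2-ium tetrafluoroborate (20 mol%), Et3N (20 mol%), toluene (0.05 M), rt → 40 °C, N2
Reagents that add atoms: none
Why: Et3N frees the triazolylidene, which adds to the ring A aldehyde; proton transfer gives the Breslow enaminol, an acyl anion equivalent at C4, which attacks the ketone carbon C3, and proton transfer with loss of the carbene releases the tertiary α-ketol. The closest known reaction type is the carbene-catalysed intramolecular aldehyde–ketone crossed benzoin cyclisation of 2-(2-oxo-2-arylethoxy)benzaldehydes to 3-hydroxychroman-4-ones. Ring C (C4–C4a–C8a–O1–C2–C3) closes in the 6-exo-trig mode, the attacked C3=O lying outside the new ring. The new stereocentre C3 is formed as a racemate because the catalyst is achiral and no other stereocentre is present, which is acceptable since step 9 removes it. The cross-selectivity needed is built into the substrate: only the aldehyde has the C–H required to become the donor, and the O1–C2 tether together with the two ortho alkoxy groups favours cyclisation over homo-benzoin dimerisation. The step also has to outrun base-induced aldol attack of the C2 methylene on the aldehyde (leading to a 2-aroylbenzofuran), which is why an acidic N-pentafluorophenyl triazolium salt that a weak amine base can deprotonate is chosen.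

Step 9
Reactants: 13 racemic 3-hydroxy-3-[3-methoxy-4-(methoxymethoxy)-5-(3-methylbut-2-en-1-yl)phenyl]-5,7-bis(methoxymethoxy)chroman-4-one
Product: 14 3-[3-methoxy-4-(methoxymethoxy)-5-(3-methylbut-2-en-1-yl)phenyl]-5,7-bis(methoxymethoxy)-4H-chromen-4-one
Conditions: SOCl2, pyridine, CH2Cl2, 0 °C
Reagents that add atoms: none
Why: Dehydration of the tertiary alcohol through its chlorosulfite ester, with pyridine-mediated E2 loss of an anti-periplanar C2 hydrogen, should give the C2=C3 bond conjugated with the C4 carbonyl, while pyridine scavenges HCl so the MOM ethers survive.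

Step 10
Reactants: 14 3-[3-methoxy-4-(methoxymethoxy)-5-(3-methylbut-2-en-1-yl)phenyl]-5,7-bis(methoxymethoxy)-4H-chromen-4-one
Product: 15 5,7-dihydroxy-3-[4-hydroxy-3-methoxy-5-(3-methylbut-2-en-1-yl)phenyl]-4H-chromen-4-one (2'-deoxypiscerythrone)
Conditions: 3 M HCl (aq), MeOH, 50 °C
Reagents that add atoms: none
Why: Acid-catalysed acetal exchange in methanol (MOM ether cleavage) should free the three phenols, with dilute acid and moderate temperature chosen so that the prenyl group is neither hydrated nor cyclised onto the neighbouring 4'-hydroxyl.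

## Compound list

1 | 4'-hydroxy-3'-methoxyacetophenone (acetovanillone) | CC(=O)c1ccc(O)c(OC)c1 | starting material
2 | 2-methylbut-3-yn-2-ol | CC(C)(O)C#C | starting material
3 | 2-methylbut-3-yn-2-yl trifluoroacetate | CC(C)(C#C)OC(=O)C(F)(F)F | intermediate
4 | 1-[3-methoxy-4-(2-methylbut-3-yn-2-yloxy)phenyl]ethan-1-one | CC(=O)c1ccc(OC(C)(C)C#C)c(OC)c1 | intermediate
5 | 1-[3-methoxy-4-(2-methylbut-3-en-2-yloxy)phenyl]ethan-1-one | CC(=O)c1ccc(OC(C)(C)C=C)c(OC)c1 | intermediate
6 | 1-[4-hydroxy-3-methoxy-5-(3-methylbut-2-en-1-yl)phenyl]ethan-1-one | CC(=O)c1cc(OC)c(O)c(CC=C(C)C)c1 | intermediate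
7 | 1-[3-methoxy-4-(methoxymethoxy)-5-(3-methylbut-2-en-1-yl)phenyl]ethan-1-one | CC(=O)c1cc(OC)c(OCOC)c(CC=C(C)C)c1 | intermediate
8 | {1-[3-methoxy-4-(methoxymethoxy)-5-(3-methylbut-2-en-1-yl)phenyl]ethenyloxy}trimethylsilane | C=C(O[Si](C)(C)C)c1cc(OC)c(OCOC)c(CC=C(C)C)c1 | intermediate
9 | 2-bromo-1-[3-methoxy-4-(methoxymethoxy)-5-(3-methylbut-2-en-1-yl)phenyl]ethan-1-one | O=C(CBr)c1cc(OC)c(OCOC)c(CC=C(C)C)c1 | intermediate
10 | 2,4,6-trihydroxybenzaldehyde | O=Cc1c(O)cc(O)cc1O | starting material
11 | 2-hydroxy-4,6-bis(methoxymethoxy)benzaldehyde | O=Cc1c(O)cc(OCOC)cc1OCOC | intermediate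
12 | 2-{2-[3-methoxy-4-(methoxymethoxy)-5-(3-methylbut-2-en-1-yl)phenyl]-2-oxoethoxy}-4,6-bis(methoxymethoxy)benzaldehyde | O=Cc1c(OCC(=O)c2cc(OC)c(OCOC)c(CC=C(C)C)c2)cc(OCOC)cc1OCOC | intermediate
13 | racemic 3-hydroxy-3-[3-methoxy-4-(methoxymethoxy)-5-(3-methylbut-2-en-1-yl)phenyl]-5,7-bis(methoxymethoxy)chroman-4-one | COCOc1cc(OCOC)c2c(c1)OCC(O)(c1cc(OC)c(OCOC)c(CC=C(C)C)c1)C2=O | intermediate
14 | 3-[3-methoxy-4-(methoxymethoxy)-5-(3-methylbut-2-en-1-yl)phenyl]-5,7-bis(methoxymethoxy)-4H-chromen-4-one | COCOc1cc(OCOC)c2c(c1)occ(-c1cc(OC)c(OCOC)c(CC=C(C)C)c1)c2=O | intermediate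
15 | 5,7-dihydroxy-3-[4-hydroxy-3-methoxy-5-(3-methylbut-2-en-1-yl)phenyl]-4H-chromen-4-one (2'-deoxypiscerythrone) | COc1cc(-c2coc3cc(O)cc(O)c3c2=O)cc(CC=C(C)C)c1O | target

## Step count and risks

Total step count: 10. Longest linear sequence: 9 steps (steps 1–5 and 7–10, from acetovanillone).

Steps most likely to fail:

1. Step 8. Carbene addition to the electron-rich aldehyde flanked by two ortho alkoxy groups may be too slow, so that the reaction stalls or base-induced aldol condensation of the C2 methylene onto the aldehyde takes over. The fallback makes C3 a vinyl nucleophile instead of making C4 an acyl anion; it sets out from 7 and 11 and comes back at 14. Ketone 7 would be converted with KN(SiMe3)2 and PhNTf2 in THF at −78 °C into the enol triflate 1-[3-methoxy-4-(methoxymethoxy)-5-(3-methylbut-2-en-1-yl)phenyl]ethenyl trifluoromethanesulfonate F1. A Nozaki–Hiyama–Kishi coupling (CrCl2, cat. NiCl2, DMF, rt) of F1 with aldehyde 11, whose free phenol the weakly basic organochromium species should tolerate, would form C3–C4 and give the racemic allylic alcohol 2-{1-hydroxy-2-[3-methoxy-4-(methoxymethoxy)-5-(3-methylbut-2-en-1-yl)phenyl]prop-2-en-1-yl}-3,5-bis(methoxymethoxy)phenol F2. MnO2 in CH2Cl2 would oxidise the benzylic-allylic alcohol to the α-aryl enone 1-[2-hydroxy-4,6-bis(methoxymethoxy)phenyl]-2-[3-methoxy-4-(methoxymethoxy)-5-(3-methylbut-2-en-1-yl)phenyl]prop-2-en-1-one F3. Its phenol would close ring C by 6-endo-trig oxa-Michael addition (K2CO3, MeOH) to the racemic isoflavanone 3-[3-methoxy-4-(methoxymethoxy)-5-(3-methylbut-2-en-1-yl)phenyl]-5,7-bis(methoxymethoxy)chroman-4-one F4. Dehydrogenation with DDQ in dioxane would then give 14, and step 10 follows.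

2. Step 9. The chlorosulfite of the tertiary benzylic α-ketol may ionise or be substituted by chloride instead of eliminating, and adventitious HCl may strip MOM groups early. The fallback reverses the order of the last two operations; it sets out from 13 and comes back at 15. Dilute HCl in MeOH would first remove the three MOM ethers to give racemic 3,5,7-trihydroxy-3-[4-hydroxy-3-methoxy-5-(3-methylbut-2-en-1-yl)phenyl]chroman-4-one F5. With the 4'-hydroxyl free, acid-catalysed E1 dehydration (TsOH, toluene, 60 °C) can pass through a para-quinone-methide-type cation at C3 that loses a C2 proton, giving 15 directly.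

3. Step 5. Electrophilic bromine may be consumed by the prenyl double bond or the electron-rich ring in competition with the silyl enol ether. The fallback avoids electrophilic halogen and the basic alkylation altogether; it sets out from 7 (with 11) and comes back at 12. Ketone 7 would be trifluoroacetylated (LiN(SiMe3)2, CF3CO2CH2CF3, THF, −78 °C) to 4,4,4-trifluoro-1-[3-methoxy-4-(methoxymethoxy)-5-(3-methylbut-2-en-1-yl)phenyl]butane-1,3-dione F6. Detrifluoroacetylative diazo transfer (MsN3, Et3N, H2O, MeCN, rt) would give 2-diazo-1-[3-methoxy-4-(methoxymethoxy)-5-(3-methylbut-2-en-1-yl)phenyl]ethan-1-one F7. Carbenoid O–H insertion into phenol 11 catalysed by Rh2(OAc)4 in CH2Cl2 at rt would then form the O1–C2 bond and give 12 under neutral conditions, replacing steps 5 and 7.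

## Further compounds

F1 | step 8 | 1-[3-methoxy-4-(methoxymethoxy)-5-(3-methylbut-2-en-1-yl)phenyl]ethenyl trifluoromethanesulfonate | C=C(OS(=O)(=O)C(F)(F)F)c1cc(OC)c(OCOC)c(CC=C(C)C)c1
F2 | step 8 | racemic 2-{1-hydroxy-2-[3-methoxy-4-(methoxymethoxy)-5-(3-methylbut-2-en-1-yl)phenyl]prop-2-en-1-yl}-3,5-bis(methoxymethoxy)phenol | C=C(C(O)c1c(O)cc(OCOC)cc1OCOC)c1cc(OC)c(OCOC)c(CC=C(C)C)c1
F3 | step 8 | 1-[2-hydroxy-4,6-bis(methoxymethoxy)phenyl]-2-[3-methoxy-4-(methoxymethoxy)-5-(3-methylbut-2-en-1-yl)phenyl]prop-2-en-1-one | C=C(C(=O)c1c(O)cc(OCOC)cc1OCOC)c1cc(OC)c(OCOC)c(CC=C(C)C)c1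
F4 | step 8 | racemic 3-[3-methoxy-4-(methoxymethoxy)-5-(3-methylbut-2-en-1-yl)phenyl]-5,7-bis(methoxymethoxy)chroman-4-one | COCOc1cc(OCOC)c2c(c1)OCC(c1cc(OC)c(OCOC)c(CC=C(C)C)c1)C2=O
F5 | step 9 | racemic 3,5,7-trihydroxy-3-[4-hydroxy-3-methoxy-5-(3-methylbut-2-en-1-yl)phenyl]chroman-4-one | COc1cc(C2(O)COc3cc(O)cc(O)c3C2=O)cc(CC=C(C)C)c1O
F6 | step 5 | 4,4,4-trifluoro-1-[3-methoxy-4-(methoxymethoxy)-5-(3-methylbut-2-en-1-yl)phenyl]butane-1,3-dione | O=C(CC(=O)C(F)(F)F)c1cc(OC)c(OCOC)c(CC=C(C)C)c1
F7 | step 5 | 2-diazo-1-[3-methoxy-4-(methoxymethoxy)-5-(3-methylbut-2-en-1-yl)phenyl]ethan-1-one | [N-]=[N+]=CC(=O)c1cc(OC)c(OCOC)c(CC=C(C)C)c1
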